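The closed vessel holds substrate and reagent, and the dawn run is this same flask, followed so far.

| flask | substrate | reagent | remark | time |
|---|---|---|---|---|
| dawn | 2 M | 1.2 M | the very flask that is asked about, followed so far |  |
| flask | 2.0 M | 1.20 M |  | 6.0 d |

dawn run (percent of the substrate charged)

| time / h | tautomer / % | target / % |
|---|---|---|
| 2.00 | 17.9 | 14.9 |
| 3.00 | 20.2 | 18.4 |
| 5.00 | 20.0 | 22.9 |
| 10.0 | 18.7 | 24.6 |
| 15.0 | 18.8 | 23.0 |
| 25.0 | 17.3 | 24.3 |
| 40.0 | 18.2 | 22.4 |

(each reading ± 1 percentage point)



- when, up to 6.0 d, the flask holds most tautomer
- the amount of tautomer, in percent of the substrate charged, at that time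

Read down the tautomer column. It shows 20.2% at 3.00 h and 18.2% at 40.0 h, a fall of 2 percentage points against a scatter of 1 point. So the readings place the top of the tautomer only loosely.

Now read the target column. From 10.0 h on, its readings wander around a mean of 23.6%. Counted one to one, the reagent charge covers 60.0% of the substrate charged. My own reckoning takes the reagent as the limiting reagent and divides the two. This gives the target share of the reagent, the part of the reagent charge that ends as target, read here as 0.393. The correction is the remainder: 36.4% of the substrate charged should then stand in some product absent from the table.

The forecast says 0.15 d (from 0.1 d to 0.23 d) and 20% (from 19% to 21.2%), adding “I see no sign of a later rise”.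

The flask holds most tautomer at 0.323 d, with 19.5%. The forecast's height stands, but its time is early by a factor of 2.15. At 0.162 d, half the best time, the flask already holds 19.1%, with readings scattered by 1 point. At the best time, reagent stands at 0.749% of its own charge. The target share, a reading, leaves 36.4% of the substrate charged as the reagent's remainder, and the flask then holds 35.7% of isomer of the product.

    substrate ⇌ tautomer (K = 1.20, k = 0.370 /h)
    substrate + reagent → isomer of the product (k = 0.410 /M/h)
    reagent + tautomer → target (k = 1.10 /M/h)
    2 substrate → homo dimer (k = 0.0110 /M/h)

In the neighbour with 0.30 M of reagent, the charge covers 15.0%, so the target share gives 5.90% of target. That neighbour ends with 6.02% of target.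

The runs come from a simulation with made-up constants; noise was put on by code.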